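**Plan**

1. Cuts: the O7 acetate and the O8 and O11 isovalerate C–O bonds (late acylations), then C8–C9, which joins fragment 1 (C9–C23 spiroketal iodo alcohol) to fragment 2 (C1–C8 acid). Inside fragment 1: C10–C11, C21–C22 and C16–C17 (the spiroketal is the decarboxylated Claisen dimer of one lactone). Inside fragment 2: C4–C5 and C2=C3.
2. Enabling feature: O11 is the fourth atom from C8 (C8–C9–C10–C11–O11), and O8 and O11 end as the same isovalerate. The C8 carboxyl is therefore first hung on O11 as an ester (a C8–O11 bond absent from the target). SmI2 then turns the C9 iodide into a carbon nucleophile that reaches the C8 carbonyl through a five-membered transition state; the O→C acyl shift makes C8–C9, frees O11 and leaves C8 as a ketone.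
3. Forward order: rings A and B form together (lactone → Claisen self-condensation → decarboxylation → spiroketal); the C2-symmetric core is desymmetrised; C21–C23, then C9–C11 are added. Fragment 2 comes from dimethyl (S)-malate. Then ester tether, key step, C8 reduction, acylations, unmasking of the C22 ketone.
4. Stereochemistry: C12/C20 from (S)-benzyl glycidyl ether; C14/C18 by cis-hydrogenation of the lactone; C16 thermodynamic; C21 and C11 by chelate-controlled Grignard additions; C10 by A(1,3)-controlled hydroboration; C7 from malate; C6 by Fráter–Seebach methylation; C5 by Felkin–Anh/1,3-anti allylation; C8 by CBS reduction matched with Felkin–Anh; C2=C3 (E) by cross-metathesis.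

Key step: step 25

Remark: the spiroketal of the target has both ring C–O bonds axial and all four ring substituents equatorial, so it is taken to be the thermodynamic isomer and is closed under equilibrating acid.

Numbering and abbreviations: C1 (methyl ester carbonyl) to C23 (ketone methyl) along the target chain; ring A = oxane O12/C12–C16, ring B = oxane O20/C16–C20; TES = SiEt3, TBS = SiMe2tBu, Bn = benzyl.

**Fragment 1 (C9–C23)**

Step 1
Reactants: 1 (2S)-2-[(benzyloxy)methyl]oxirane [(S)-benzyl glycidyl ether]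
Product: 2 (2S)-1-(benzyloxy)-4-methylpent-4-en-2-ol
Conditions: CH2=C(CH3)MgBr, CuI (10 mol %), THF, −30 °C
Reagents that add atoms: isopropenylmagnesium bromide, CC(=C)[Mg]Br
Why: Copper-catalysed Grignard opening of the terminal epoxide at its CH2 carbon leaves the carbinol centre (future C12 and C20) as it was in the glycidyl ether.

Step 2
Reactants: 2 (2S)-1-(benzyloxy)-4-methylpent-4-en-2-ol
Product: 3 (2S)-1-(benzyloxy)-4-methylpent-4-en-2-yl prop-2-enoate
Conditions: CH2=CHCOCl, Et3N, 4-(dimethylamino)pyridine (cat.), CH2Cl2, 0 °C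
Reagents that add atoms: acryloyl chloride, C=CC(Cl)=O
Why: O-Acylation of the secondary alcohol sets up the diene for ring closure.

Step 3
Reactants: 3 (2S)-1-(benzyloxy)-4-methylpent-4-en-2-yl prop-2-enoate
Product: 4 (6S)-6-[(benzyloxy)methyl]-4-methyl-5,6-dihydro-2H-pyran-2-one
Conditions: second-generation Grubbs catalyst RuCl2(=CHPh)(PCy3)(H2IMes) (5 mol %), toluene, 80 °C
Reagents that add atoms: none
Why: Ring-closing metathesis of the acrylate onto the 1,1-disubstituted alkene should close the six-membered unsaturated lactone with loss of ethylene.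

Step 4
Reactants: 4 (6S)-6-[(benzyloxy)methyl]-4-methyl-5,6-dihydro-2H-pyran-2-one
Product: 5 (4S,6S)-6-[(benzyloxy)methyl]-4-methyloxan-2-one (4,6-cis lactone)
Conditions: H2 (1 atm), PtO2, EtOAc, rt
Reagents that add atoms: none
Why: Heterogeneous hydrogenation should add hydrogen to the ring face opposite the C6 substituent and so give the cis-4,6 lactone (future C14 and C18), while platinum leaves the benzyl ether intact.

Step 5
Reactants: 5 (4S,6S)-6-[(benzyloxy)methyl]-4-methyloxan-2-one (two molecules)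
Product: 7 (2S,4S,8S,10S)-2,8-bis[(benzyloxy)methyl]-4,10-dimethyl-1,7-dioxaspiro[5.5]undecane (C2-symmetric, rings A and B), via Claisen adduct 6 (not isolated)
Conditions: LiN(iPr)2 (0.55 equiv), THF, −78 °C to rt; then 3 M aq. HCl, THF, 60 °C
Reagents that add atoms: none
Why: Claisen self-condensation of the lactone enolate with a second lactone, then acid hydrolysis, decarboxylation of the β-keto acid and acetalisation (two 6-exo closures onto C16) should give the doubly anomeric spiroketal, with C16 set under thermodynamic control.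

Step 6
Reactants: 7 bis-benzyl spiroketal
Product: 8 [(2S,4S,8S,10S)-4,10-dimethyl-1,7-dioxaspiro[5.5]undecane-2,8-diyl]dimethanol
Conditions: H2 (1 atm), Pd(OH)2/C, EtOAc/EtOH, rt
Reagents that add atoms: none
Why: Neutral hydrogenolysis removes both benzyl ethers without touching the spiroketal; the benzyl groups had kept O11 and O21 out of the acetalisation.

Step 7
Reactants: 8 spiroketal diol
Product: 9 [(2S,4S,8S,10S)-4,10-dimethyl-8-{[(triethylsilyl)oxy]methyl}-1,7-dioxaspiro[5.5]undecan-2-yl]methanol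
Conditions: Et3SiCl (1.0 equiv), imidazole, CH2Cl2, −20 °C
Reagents that add atoms: chlorotriethylsilane, CC[Si](Cl)(CC)CC
Why: The two hydroxymethyl groups are homotopic (C2 axis), so monosilylation can give only one compound and serves to tell the two ends apart (8 and the bis-ether are recycled).

Step 8
Reactants: 9 mono-TES ether
Product: 10 (2S,4S,8S,10S)-4,10-dimethyl-8-{[(triethylsilyl)oxy]methyl}-1,7-dioxaspiro[5.5]undecane-2-carbaldehyde (C21 aldehyde)
Conditions: Dess–Martin periodinane, NaHCO3, CH2Cl2, 0 °C to rt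
Reagents that add atoms: none
Why: Buffered Dess–Martin oxidation of the primary alcohol leaves the silyl ether and the α-alkoxy stereocentre untouched.

Step 9
Reactants: 10 C21 aldehyde
Product: 11 (1S)-1-[(2S,4S,8S,10S)-4,10-dimethyl-8-{[(triethylsilyl)oxy]methyl}-1,7-dioxaspiro[5.5]undecan-2-yl]-2,3-dimethylbut-2-en-1-ol
Conditions: (CH3)2C=C(CH3)MgBr (from 2-bromo-3-methylbut-2-ene and Mg), MgBr2·OEt2, CH2Cl2, −78 °C
Reagents that add atoms: (3-methylbut-2-en-2-yl)magnesium bromide, CC(C)=C(C)[Mg]Br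
Why: Cram-chelate Grignard addition, with magnesium bridging the aldehyde oxygen and ring oxygen O20, should give the 20,21-syn carbinol; the tetrasubstituted alkene is the latent C22 ketone, inert to 9-BBN and the most ozone-reactive alkene at the end.

Step 10
Reactants: 11 allylic alcohol
Product: 12 TBS ether of 11 (C21–OTBS, C11–OTES)
Conditions: tBuMe2SiOTf, 2,6-lutidine, CH2Cl2, −78 to 0 °C
Reagents that add atoms: tert-butyldimethylsilyl trifluoromethanesulfonate, CC(C)(C)[Si](C)(C)OS(=O)(=O)C(F)(F)F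
Why: Silylation of the hindered secondary alcohol gives the O21 protecting group that is carried to the last step.

Step 11
Reactants: 12 bis-silyl ether
Product: 13 (2S,4S,8S,10S)-8-{(1S)-1-[(tert-butyldimethylsilyl)oxy]-2,3-dimethylbut-2-en-1-yl}-4,10-dimethyl-1,7-dioxaspiro[5.5]undecane-2-carbaldehyde (C11 aldehyde)
Conditions: (COCl)2, DMSO, CH2Cl2, −78 to −30 °C; then Et3N
Reagents that add atoms: none
Why: Swern conditions cleave and oxidise a primary triethylsilyl ether in one operation (oxidative desilylation through the alkoxysulfonium salt), while the secondary TBS ether survives.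

Step 12
Reactants: 13 C11 aldehyde
Product: 14 (1S)-1-[(2S,4S,8S,10S)-8-{(1S)-1-[(tert-butyldimethylsilyl)oxy]-2,3-dimethylbut-2-en-1-yl}-4,10-dimethyl-1,7-dioxaspiro[5.5]undecan-2-yl]-2-methylprop-2-en-1-ol
Conditions: CH2=C(CH3)MgBr, MgBr2·OEt2, CH2Cl2, −78 °C
Reagents that add atoms: isopropenylmagnesium bromide, CC(=C)[Mg]Br
Why: A second Cram-chelate Grignard addition, now through ring oxygen O12, should set C11 syn to O12 and bring in C9, C10 and the C10 methyl carbon as an isopropenyl group.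

Step 13
Reactants: 14 isopropenyl carbinol
Product: 16 (1S,2S)-2-methyl-1-[spiroketal of 14]propane-1,3-diol (C9–OH, C11–OH), via B-alkyl-9-BBN 15 (not isolated)
Conditions: 9-BBN (3 equiv), THF, 0 °C to rt; then NaOH, H2O2, 0 °C
Reagents that add atoms: hydrogen peroxide, OO
Why: Hydroboration–oxidation, in which 9-BBN attacks only the 1,1-disubstituted alkene (the tetrasubstituted one is inert) from the face dictated by A(1,3) strain at C11, should give the 10,11-anti 1,3-diol and so set C10.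

Step 14
Reactants: 16 1,3-diol
Product: 17 (1S,2R)-3-iodo-2-methyl-1-[spiroketal of 14]propan-1-ol (fragment 1: C9–I, C11–OH)
Conditions: I2, PPh3, imidazole, CH2Cl2, 0 °C
Reagents that add atoms: iodine, I-I
Why: Appel-type iodination with PPh3, iodine and imidazole is selective for the primary hydroxyl and leaves the hindered C11–OH free for the tether.

**Fragment 2 (C1–C8)**

Step 15
Reactants: 18 dimethyl (2S)-2-hydroxybutanedioate [dimethyl (S)-malate]
Product: 20 dimethyl (2S,3R)-2-hydroxy-3-methylbutanedioate, via dilithium dianion 19 (not isolated)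
Conditions: LiN(SiMe3)2 (2.2 equiv), THF, −78 °C; then CH3I, −78 to −20 °C; aq. NH4Cl
Reagents that add atoms: iodomethane, IC
Why: Fráter–Seebach alkylation, in which the chelated alkoxide enolate is methylated anti to the alkoxide, should set C6 relative to C7.

Step 16
Reactants: 20 dimethyl (2S,3R)-2-hydroxy-3-methylbutanedioate
Product: 21 methyl (2R,3S)-3,4-dihydroxy-2-methylbutanoate
Conditions: BH3·SMe2, NaBH4 (5 mol %), THF, 0 °C to rt; then MeOH
Reagents that add atoms: none
Why: Hydroxyl-directed borane reduction takes only the α-hydroxy ester (C8), through a cyclic alkoxyborane, and leaves the distal ester (C5); 21 is used crude to avoid lactonisation.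

Step 17
Reactants: 21 methyl (2R,3S)-3,4-dihydroxy-2-methylbutanoate
Product: 22 methyl (2R,3S)-2-methyl-3,4-bis[(triethylsilyl)oxy]butanoate
Conditions: Et3SiCl (2.4 equiv), imidazole, DMF, 0 °C to rt
Reagents that add atoms: chlorotriethylsilane, CC[Si](Cl)(CC)CC
Why: Bis-silylation gives the lasting O7 protection and a primary silyl ether at C8 that can later be oxidised directly.

Step 18
Reactants: 22 bis-TES ester
Product: 23 (2R,3S)-2-methyl-3,4-bis[(triethylsilyl)oxy]butanal
Conditions: iBu2AlH (1.1 equiv), CH2Cl2, −78 °C; aq. potassium sodium tartrate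
Reagents that add atoms: none
Why: Partial reduction of the methyl ester at low temperature stops at the aluminium hemiacetal and should release the aldehyde without epimerising C6.

Step 19
Reactants: 23 (2R,3S)-2-methyl-3,4-bis[(triethylsilyl)oxy]butanal
Product: 24 (4R,5S,6S)-5-methyl-6,7-bis[(triethylsilyl)oxy]hept-1-en-4-ol
Conditions: allyltrimethylsilane, BF3·OEt2, CH2Cl2, −78 °C
Reagents that add atoms: allyltrimethylsilane, C=CC[Si](C)(C)C
Why: Hosomi–Sakurai allylation, in which Felkin–Anh control by the α-methyl group and 1,3-anti induction by the β-silyloxy group reinforce each other, should set C5 syn to the C6 methyl and anti to O7.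

Step 20
Reactants: 24 homoallylic alcohol
Product: 25 (4R,5S,6S)-5-methyl-6,7-bis[(triethylsilyl)oxy]hept-1-en-4-yl propanoate
Conditions: (EtCO)2O, Et3N, 4-(dimethylamino)pyridine (cat.), CH2Cl2, rt
Reagents that add atoms: propanoic anhydride, CCC(=O)OC(=O)CC
Why: Acylation installs the C5 propanoate of the target at the only free hydroxyl.

Step 21
Reactants: 25 propanoate
Product: 26 methyl (2E,5R,6S,7S)-2,6-dimethyl-5-(propanoyloxy)-7,8-bis[(triethylsilyl)oxy]oct-2-enoate
Conditions: methyl methacrylate (10 equiv), second-generation Grubbs catalyst RuCl2(=CHPh)(PCy3)(H2IMes) (5 mol %), CH2Cl2, 40 °C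
Reagents that add atoms: methyl methacrylate, C=C(C)C(=O)OC
Why: Olefin cross-metathesis of the terminal alkene with a 1,1-disubstituted acrylate should give the thermodynamically favoured (E)-trisubstituted enoate.

Step 22
Reactants: 26 enoate bis-TES ether
Product: 27 methyl (2E,5R,6S,7S)-2,6-dimethyl-8-oxo-5-(propanoyloxy)-7-[(triethylsilyl)oxy]oct-2-enoate
Conditions: (COCl)2, DMSO, CH2Cl2, −78 to −35 °C; then Et3N
Reagents that add atoms: none
Why: Swern oxidative desilylation converts only the primary TES ether into the aldehyde; the secondary O7–TES group stays.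

Step 23
Reactants: 27 α-silyloxy aldehyde
Product: 28 (2S,3S,4R,6E)-8-methoxy-3,7-dimethyl-8-oxo-4-(propanoyloxy)-2-[(triethylsilyl)oxy]oct-6-enoic acid (fragment 2)
Conditions: NaClO2, NaH2PO4, 2-methylbut-2-ene, tBuOH/H2O, 0 °C
Reagents that add atoms: sodium chlorite, [Na+].[O-]Cl=O
Why: Pinnick oxidation converts the aldehyde into the acid under mildly acidic conditions that should not epimerise C7.

**Union and end game**

Step 24
Reactants: 28 fragment 2 acid; 17 fragment 1 iodo alcohol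
Product: 30 C8–O11 ester of 28 with 17 (tethered compound, C9–I), via mixed anhydride 29 (not isolated)
Conditions: 2,4,6-trichlorobenzoyl chloride, Et3N, THF, rt; then 17, 4-(dimethylamino)pyridine, toluene, rt
Reagents that add atoms: none
Why: Yamaguchi esterification joins the fragments through the temporary C8–O11 ester, a bond that is not in the target.

Step 25
Reactants: 30 tethered iodo ester
Product: 32 C1–C23 γ-hydroxy ketone (C8=O, C11–OH, C7–OTES, C21–OTBS), via C9 alkylsamarium diiodide 31 (not isolated)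
Conditions: SmI2 (2.1 equiv, added slowly), Fe(PhCOCHCOPh)3 (2 mol %), THF, −78 to −20 °C; then aq. NH4Cl
Reagents that add atoms: none
Why: Two single-electron transfers from SmI2 (divalent samarium) convert the C9–I bond into the alkylsamarium 31 (trivalent samarium), which adds to the C8 ester carbonyl through a five-membered transition state (C9, C10, C11, O11, C8); the cyclic samarium hemiketalate opens on work-up to the γ-hydroxy ketone, a net 1,4 O→C acyl shift. The closest known reaction type is the SmI2-promoted intramolecular nucleophilic acyl substitution (intramolecular Barbier-type acylation) of 3-iodopropyl esters to 4-hydroxy ketones, catalysed by trivalent iron. The only ring closed is the transient oxolane hemiketal, formed by 5-exo-trig attack on C8=O, and it is not kept. No stereocentre is created; C10 and C11 are spectators, and C7, although α to the new carbonyl, stays masked in the hemiketalate until the quench. The step needs chemoselectivity: the iodide must be reduced before the enoate and the other esters (no HMPA, no proton donor); only the tethered ester may be attacked (only C8 lies within five-membered reach of C9, the propanoate and methyl ester would need rings of ten or more atoms); and the α-silyloxy ketone must not be reduced further (it persists as the hemiketalate, and only two equivalents of SmI2 are added slowly). The tether is consumed in the step and sets free O11 together with the C8 carbonyl, the two oxygen sites that later carry the identical isovalerates.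

Step 26
Reactants: 32 γ-hydroxy ketone
Product: 33 C1–C23 (8S)-8,11-diol (C7–OTES, C21–OTBS)
Conditions: (R)-2-methyl-CBS-oxazaborolidine [(R)-1-methyl-3,3-diphenyltetrahydro-1H,3H-pyrrolo[1,2-c][1,3,2]oxazaborole] (1 equiv), catecholborane, toluene, −78 °C; then MeOH, pH 7 buffer
Reagents that add atoms: none
Why: Corey–Bakshi–Shibata reduction, with the α-branched C7 side as the large group, should give the (8S)-carbinol; this reagent control is matched with the Felkin–Anh preference of the α-silyloxy ketone (7,8-syn), and catecholborane spares both alkenes and the esters.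

Step 27
Reactants: 33 8,11-diol
Product: 34 C1–C23 8,11-bis(3-methylbutanoate) (C7–OTES, C21–OTBS)
Conditions: (iPrCH2CO)2O, Et3N, 4-(dimethylamino)pyridine, CH2Cl2, rt
Reagents that add atoms: 3-methylbutanoic anhydride, CC(C)CC(=O)OC(=O)CC(C)C
Why: One acylation installs both isovalerates on the two hydroxyls that the key step and the reduction set free.

Step 28
Reactants: 34 bis-isovalerate
Product: 35 C7 alcohol (C21–OTBS retained)
Conditions: pyridinium p-toluenesulfonate (cat.), MeOH/CH2Cl2, 0 °C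
Reagents that add atoms: none
Why: Mild acid methanolysis removes the secondary TES ether much faster than the hindered secondary TBS ether and is too mild for acyl migration.

Step 29
Reactants: 35 C7 alcohol
Product: 36 C7 acetate
Conditions: Ac2O, pyridine, 4-(dimethylamino)pyridine (cat.), CH2Cl2, rt
Reagents that add atoms: acetic anhydride, CC(=O)OC(C)=O
Why: Acetylation of the last free hydroxyl completes the ester pattern.

Step 30
Reactants: 36 C7 acetate
Product: 38 C22 methyl ketone with C21–OTBS, via C22 ozonide 37 (not isolated)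
Conditions: O3 (dosed to one equivalent), CH2Cl2, −78 °C; then Me2S, −78 °C to rt
Reagents that add atoms: ozone, [O-][O+]=O
Why: Ozonolysis with reductive work-up cleaves the electron-rich tetrasubstituted alkene far faster than the electron-poor trisubstituted enoate and unmasks the C22 ketone with loss of acetone.

Step 31
Reactants: 38 α-silyloxy ketone
Product: 39 CNP0165569.4 (target)
Conditions: HF·pyridine, pyridine, THF, 0 °C to rt
Reagents that add atoms: none
Why: Buffered fluoride desilylation frees the C21 hydroxyl under conditions that should not cleave or shift the five esters or epimerise the α-hydroxy ketone.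

**Compound list**

1 | (2S)-2-[(benzyloxy)methyl]oxirane | C(OCc1ccccc1)[C@@H]1CO1 | starting material
2 | (2S)-1-(benzyloxy)-4-methylpent-4-en-2-ol | CC(=C)C[C@H](O)COCc1ccccc1 | intermediate
3 | (2S)-1-(benzyloxy)-4-methylpent-4-en-2-yl prop-2-enoate | CC(=C)C[C@H](OC(=O)C=C)COCc1ccccc1 | intermediate
4 | (6S)-6-[(benzyloxy)methyl]-4-methyl-5,6-dihydro-2H-pyran-2-one | O=C1C=C(C)C[C@@H](COCc2ccccc2)O1 | intermediate
5 | (4S,6S)-6-[(benzyloxy)methyl]-4-methyloxan-2-one (cis) | O=C1C[C@@H](C)C[C@@H](COCc2ccccc2)O1 | intermediate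
6 | Claisen adduct: (4S,6S)-3-[(3S,5S)-6-(benzyloxy)-5-hydroxy-3-methylhexanoyl]-6-[(benzyloxy)methyl]-4-methyloxan-2-one (C3 enolisable, unassigned) | O=C1O[C@H](COCc2ccccc2)C[C@H](C)C1C(=O)C[C@@H](C)C[C@H](O)COCc1ccccc1 | intermediate
7 | (2S,4S,8S,10S)-2,8-bis[(benzyloxy)methyl]-4,10-dimethyl-1,7-dioxaspiro[5.5]undecane (each ring oxygen axial on the other ring) | C(OCc1ccccc1)[C@@H]2C[C@H](C)C[C@]3(C[C@@H](C)C[C@@H](COCc4ccccc4)O3)O2 | intermediate
8 | [(2S,4S,8S,10S)-4,10-dimethyl-1,7-dioxaspiro[5.5]undecane-2,8-diyl]dimethanol | OC[C@@H]1C[C@H](C)C[C@]2(C[C@@H](C)C[C@@H](CO)O2)O1 | intermediate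
9 | mono-TES ether of 8 (C11–OTES, C21–OH) | CC[Si](CC)(CC)OC[C@@H]1C[C@H](C)C[C@]2(C[C@@H](C)C[C@@H](CO)O2)O1 | intermediate
10 | C21 aldehyde (C11–OTES) | CC[Si](CC)(CC)OC[C@@H]1C[C@H](C)C[C@]2(C[C@@H](C)C[C@@H](C=O)O2)O1 | intermediate
11 | C21 (1S)-allylic alcohol with 2,3-dimethylbut-2-enyl terminus (C11–OTES) | CC[Si](CC)(CC)OC[C@@H]1C[C@H](C)C[C@]2(C[C@@H](C)C[C@@H]([C@@H](O)C(C)=C(C)C)O2)O1 | intermediate
12 | TBS ether of 11 (C21–OTBS, C11–OTES) | CC[Si](CC)(CC)OC[C@@H]1C[C@H](C)C[C@]2(C[C@@H](C)C[C@@H]([C@@H](O[Si](C)(C)C(C)(C)C)C(C)=C(C)C)O2)O1 | intermediate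
13 | C11 aldehyde (C21–OTBS) | O=C[C@@H]1C[C@H](C)C[C@]2(C[C@@H](C)C[C@@H]([C@@H](O[Si](C)(C)C(C)(C)C)C(C)=C(C)C)O2)O1 | intermediate
14 | C11 (1S)-isopropenyl carbinol (C21–OTBS) | CC(=C)[C@H](O)[C@@H]1C[C@H](C)C[C@]2(C[C@@H](C)C[C@@H]([C@@H](O[Si](C)(C)C(C)(C)C)C(C)=C(C)C)O2)O1 | intermediate
15 | B-alkyl-9-BBN at C9 with O11 borinate | C1CC2CCCC(C1)B2C[C@H](C)[C@H](OB3C4CCCC3CCC4)[C@@H]5C[C@H](C)C[C@]6(C[C@@H](C)C[C@@H]([C@@H](O[Si](C)(C)C(C)(C)C)C(C)=C(C)C)O6)O5 | intermediate
16 | (10S,11S)-C9,C11-diol (C21–OTBS) | OC[C@H](C)[C@H](O)[C@@H]1C[C@H](C)C[C@]2(C[C@@H](C)C[C@@H]([C@@H](O[Si](C)(C)C(C)(C)C)C(C)=C(C)C)O2)O1 | intermediate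
17 | fragment 1: C9 iodide, C11–OH, C21–OTBS | IC[C@H](C)[C@H](O)[C@@H]1C[C@H](C)C[C@]2(C[C@@H](C)C[C@@H]([C@@H](O[Si](C)(C)C(C)(C)C)C(C)=C(C)C)O2)O1 | intermediate
18 | dimethyl (2S)-2-hydroxybutanedioate | COC(=O)C[C@H](O)C(=O)OC | starting material
19 | dilithium alkoxide enolate of 18 | COC(=O)[C@@H]([O-])C=C([O-])OC.[Li+].[Li+] | intermediate
20 | dimethyl (2S,3R)-2-hydroxy-3-methylbutanedioate | COC(=O)[C@H](C)[C@H](O)C(=O)OC | intermediate
21 | methyl (2R,3S)-3,4-dihydroxy-2-methylbutanoate | COC(=O)[C@H](C)[C@H](O)CO | intermediate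
22 | methyl (2R,3S)-2-methyl-3,4-bis[(triethylsilyl)oxy]butanoate | COC(=O)[C@H](C)[C@H](O[Si](CC)(CC)CC)CO[Si](CC)(CC)CC | intermediate
23 | (2R,3S)-2-methyl-3,4-bis[(triethylsilyl)oxy]butanal | O=C[C@H](C)[C@H](O[Si](CC)(CC)CC)CO[Si](CC)(CC)CC | intermediate
24 | (4R,5S,6S)-5-methyl-6,7-bis[(triethylsilyl)oxy]hept-1-en-4-ol | C=CC[C@@H](O)[C@H](C)[C@H](O[Si](CC)(CC)CC)CO[Si](CC)(CC)CC | intermediate
25 | (4R,5S,6S)-5-methyl-6,7-bis[(triethylsilyl)oxy]hept-1-en-4-yl propanoate | C=CC[C@@H](OC(=O)CC)[C@H](C)[C@H](O[Si](CC)(CC)CC)CO[Si](CC)(CC)CC | intermediate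
26 | methyl (2E,5R,6S,7S)-2,6-dimethyl-5-(propanoyloxy)-7,8-bis[(triethylsilyl)oxy]oct-2-enoate | COC(=O)/C(C)=C/C[C@@H](OC(=O)CC)[C@H](C)[C@H](O[Si](CC)(CC)CC)CO[Si](CC)(CC)CC | intermediate
27 | methyl (2E,5R,6S,7S)-2,6-dimethyl-8-oxo-5-(propanoyloxy)-7-[(triethylsilyl)oxy]oct-2-enoate | COC(=O)/C(C)=C/C[C@@H](OC(=O)CC)[C@H](C)[C@H](O[Si](CC)(CC)CC)C=O | intermediate
28 | fragment 2: (2S,3S,4R,6E)-8-methoxy-3,7-dimethyl-8-oxo-4-(propanoyloxy)-2-[(triethylsilyl)oxy]oct-6-enoic acid | COC(=O)/C(C)=C/C[C@@H](OC(=O)CC)[C@H](C)[C@H](O[Si](CC)(CC)CC)C(O)=O | intermediate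
29 | mixed anhydride of 28 with 2,4,6-trichlorobenzoic acid | COC(=O)/C(C)=C/C[C@@H](OC(=O)CC)[C@H](C)[C@H](O[Si](CC)(CC)CC)C(=O)OC(=O)c1c(Cl)cc(Cl)cc1Cl | intermediate
30 | tethered ester: acyl group of 28 on O11 of 17 (C9–I) | COC(=O)/C(C)=C/C[C@@H](OC(=O)CC)[C@H](C)[C@H](O[Si](CC)(CC)CC)C(=O)O[C@@H]([C@@H](C)CI)[C@@H]1C[C@H](C)C[C@]2(C[C@@H](C)C[C@@H]([C@@H](O[Si](C)(C)C(C)(C)C)C(C)=C(C)C)O2)O1 | intermediate
31 | C9 alkylsamarium diiodide of 30 | COC(=O)/C(C)=C/C[C@@H](OC(=O)CC)[C@H](C)[C@H](O[Si](CC)(CC)CC)C(=O)O[C@@H]([C@@H](C)C[Sm](I)I)[C@@H]1C[C@H](C)C[C@]2(C[C@@H](C)C[C@@H]([C@@H](O[Si](C)(C)C(C)(C)C)C(C)=C(C)C)O2)O1 | intermediate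
32 | C1–C23 γ-hydroxy ketone (C8=O, C11–OH, C7–OTES, C21–OTBS) | COC(=O)/C(C)=C/C[C@@H](OC(=O)CC)[C@H](C)[C@H](O[Si](CC)(CC)CC)C(=O)C[C@H](C)[C@H](O)[C@@H]1C[C@H](C)C[C@]2(C[C@@H](C)C[C@@H]([C@@H](O[Si](C)(C)C(C)(C)C)C(C)=C(C)C)O2)O1 | intermediate
33 | (8S)-8,11-diol (C7–OTES, C21–OTBS) | COC(=O)/C(C)=C/C[C@@H](OC(=O)CC)[C@H](C)[C@H](O[Si](CC)(CC)CC)[C@@H](O)C[C@H](C)[C@H](O)[C@@H]1C[C@H](C)C[C@]2(C[C@@H](C)C[C@@H]([C@@H](O[Si](C)(C)C(C)(C)C)C(C)=C(C)C)O2)O1 | intermediate
34 | 8,11-bis(3-methylbutanoate) (C7–OTES, C21–OTBS) | COC(=O)/C(C)=C/C[C@@H](OC(=O)CC)[C@H](C)[C@H](O[Si](CC)(CC)CC)[C@@H](OC(=O)CC(C)C)C[C@H](C)[C@H](OC(=O)CC(C)C)[C@@H]1C[C@H](C)C[C@]2(C[C@@H](C)C[C@@H]([C@@H](O[Si](C)(C)C(C)(C)C)C(C)=C(C)C)O2)O1 | intermediate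
35 | C7 alcohol (C21–OTBS) | COC(=O)/C(C)=C/C[C@@H](OC(=O)CC)[C@H](C)[C@H](O)[C@@H](OC(=O)CC(C)C)C[C@H](C)[C@H](OC(=O)CC(C)C)[C@@H]1C[C@H](C)C[C@]2(C[C@@H](C)C[C@@H]([C@@H](O[Si](C)(C)C(C)(C)C)C(C)=C(C)C)O2)O1 | intermediate
36 | C7 acetate (C21–OTBS, alkene at C22) | COC(=O)/C(C)=C/C[C@@H](OC(=O)CC)[C@H](C)[C@H](OC(C)=O)[C@@H](OC(=O)CC(C)C)C[C@H](C)[C@H](OC(=O)CC(C)C)[C@@H]1C[C@H](C)C[C@]2(C[C@@H](C)C[C@@H]([C@@H](O[Si](C)(C)C(C)(C)C)C(C)=C(C)C)O2)O1 | intermediate
37 | C22 ozonide (1,2,4-trioxolane) of 36 | COC(=O)/C(C)=C/C[C@@H](OC(=O)CC)[C@H](C)[C@H](OC(C)=O)[C@@H](OC(=O)CC(C)C)C[C@H](C)[C@H](OC(=O)CC(C)C)[C@@H]1C[C@H](C)C[C@]2(C[C@@H](C)C[C@@H]([C@@H](O[Si](C)(C)C(C)(C)C)C3(C)OOC(C)(C)O3)O2)O1 | intermediate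
38 | C22 ketone, C21–OTBS | COC(=O)/C(C)=C/C[C@@H](OC(=O)CC)[C@H](C)[C@H](OC(C)=O)[C@@H](OC(=O)CC(C)C)C[C@H](C)[C@H](OC(=O)CC(C)C)[C@@H]1C[C@H](C)C[C@]2(C[C@@H](C)C[C@@H]([C@@H](O[Si](C)(C)C(C)(C)C)C(C)=O)O2)O1 | intermediate
39 | CNP0165569.4 | CCC(=O)O[C@H](C/C=C(\C)C(=O)OC)[C@H](C)[C@H](OC(C)=O)[C@H](C[C@H](C)[C@H](OC(=O)CC(C)C)[C@@H]1C[C@H](C)C[C@]2(C[C@@H](C)C[C@@H]([C@@H](O)C(C)=O)O2)O1)OC(=O)CC(C)C | target

**Totals**

Total step count: 31. Longest linear sequence: 22 steps (steps 1–14, then 24–31).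

**Steps most likely to fail, with fallbacks**

Risk at step 25 (key step): the alkylsamarium may be protonated to C9–H before it reaches the carbonyl, or the ketone, once released from the hemiketalate, may lose its C7 silyloxy group by further electron transfer. The fallback sets out from 17 and 28 and comes back to the route at 34. Iodo alcohol 17 is acylated with 3-methylbutanoic anhydride and 4-(dimethylamino)pyridine to the C9 iodide 11-(3-methylbutanoate) F1. Activated zinc dust in N,N-dimethylacetamide/THF inserts into the C–I bond of F1 to give the C9 alkylzinc iodide 11-(3-methylbutanoate) F2. Acid 28 is converted with EtSH, dicyclohexylcarbodiimide and 4-(dimethylamino)pyridine into the fragment 2 S-ethyl thioester F3. Fukuyama coupling of F2 with F3 (PdCl2(PPh3)2, toluene/THF, rt) gives the C8 ketone 11-(3-methylbutanoate) F4. CBS reduction of F4 as in step 26 gives the (8S)-alcohol 11-(3-methylbutanoate) F5, and acylation of F5 with 3-methylbutanoic anhydride gives 34.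

Risk at step 5: the Claisen adduct may revert or oligomerise, or the lactone may be consumed by proton transfer, before the decarboxylation. The fallback sets out from 5 and comes back to the route at 7. Lactone 5 is opened with LiOH in THF/H2O to lithium (3S,5S)-6-(benzyloxy)-5-hydroxy-3-methylhexanoate F6. Silylation of F6 with tBuMe2SiCl and imidazole in DMF gives tert-butyldimethylsilyl (3S,5S)-6-(benzyloxy)-5-[(tert-butyldimethylsilyl)oxy]-3-methylhexanoate F7, and K2CO3 in MeOH/H2O cleaves only the silyl ester of F7 to give (3S,5S)-6-(benzyloxy)-5-[(tert-butyldimethylsilyl)oxy]-3-methylhexanoic acid F8. Decarboxylative iodination of F8 (PhI(OAc)2, iodine, visible light) gives (2S,4S)-1-(benzyloxy)-2-[(tert-butyldimethylsilyl)oxy]-5-iodo-4-methylpentane F9, one carbon shorter than the acid. Iodine–lithium exchange (tBuLi, Et2O, −78 °C) turns F9 into the C17–C21 alkyllithium F10, which adds to a second molecule of 5 and gives, after aq. NH4Cl, the open-chain C11–C21 hydroxy ketone F11. Aqueous HCl in THF removes the silyl group of F11 and closes both rings to 7.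

Risk at step 24: acylation of the hindered C11 hydroxyl by the α-silyloxy acid may be slow, and the primary iodide may alkylate the acyl-transfer catalyst. The fallback sets out from 14 and 28 and comes back to the route at 30. The tether is made before the iodide exists: 28 and allylic alcohol 14 are esterified under Yamaguchi conditions, now with heating, to the allylic C8–O11 ester F12. Hydroboration of the isopropenyl group of F12 with 9-BBN sets C10 as in step 13 and gives the tethered C9 B-alkyl-9-BBN F13. NaBO3 oxidises F13 to the tethered C9 primary alcohol F14. Iodine, PPh3 and imidazole convert F14 into 30.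

Further compounds

F1 | step 25 | C9 iodide 11-(3-methylbutanoate) | IC[C@H](C)[C@H](OC(=O)CC(C)C)[C@@H]1C[C@H](C)C[C@]2(C[C@@H](C)C[C@@H]([C@@H](O[Si](C)(C)C(C)(C)C)C(C)=C(C)C)O2)O1
F2 | step 25 | C9 alkylzinc iodide 11-(3-methylbutanoate) | I[Zn]C[C@H](C)[C@H](OC(=O)CC(C)C)[C@@H]1C[C@H](C)C[C@]2(C[C@@H](C)C[C@@H]([C@@H](O[Si](C)(C)C(C)(C)C)C(C)=C(C)C)O2)O1
F3 | step 25 | fragment 2 S-ethyl thioester | COC(=O)/C(C)=C/C[C@@H](OC(=O)CC)[C@H](C)[C@H](O[Si](CC)(CC)CC)C(=O)SCC
F4 | step 25 | C8 ketone 11-(3-methylbutanoate) | COC(=O)/C(C)=C/C[C@@H](OC(=O)CC)[C@H](C)[C@H](O[Si](CC)(CC)CC)C(=O)C[C@H](C)[C@H](OC(=O)CC(C)C)[C@@H]1C[C@H](C)C[C@]2(C[C@@H](C)C[C@@H]([C@@H](O[Si](C)(C)C(C)(C)C)C(C)=C(C)C)O2)O1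
F5 | step 25 | (8S)-alcohol 11-(3-methylbutanoate) | COC(=O)/C(C)=C/C[C@@H](OC(=O)CC)[C@H](C)[C@H](O[Si](CC)(CC)CC)[C@@H](O)C[C@H](C)[C@H](OC(=O)CC(C)C)[C@@H]1C[C@H](C)C[C@]2(C[C@@H](C)C[C@@H]([C@@H](O[Si](C)(C)C(C)(C)C)C(C)=C(C)C)O2)O1
F6 | step 5 | lithium (3S,5S)-6-(benzyloxy)-5-hydroxy-3-methylhexanoate | [Li+].[O-]C(=O)C[C@@H](C)C[C@H](O)COCc1ccccc1
F7 | step 5 | tert-butyldimethylsilyl (3S,5S)-6-(benzyloxy)-5-[(tert-butyldimethylsilyl)oxy]-3-methylhexanoate | CC(C)(C)[Si](C)(C)OC(=O)C[C@@H](C)C[C@H](O[Si](C)(C)C(C)(C)C)COCc1ccccc1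
F8 | step 5 | (3S,5S)-6-(benzyloxy)-5-[(tert-butyldimethylsilyl)oxy]-3-methylhexanoic acid | OC(=O)C[C@@H](C)C[C@H](O[Si](C)(C)C(C)(C)C)COCc1ccccc1
F9 | step 5 | (2S,4S)-1-(benzyloxy)-2-[(tert-butyldimethylsilyl)oxy]-5-iodo-4-methylpentane | IC[C@@H](C)C[C@H](O[Si](C)(C)C(C)(C)C)COCc1ccccc1
F10 | step 5 | C17–C21 alkyllithium | [Li]C[C@@H](C)C[C@H](O[Si](C)(C)C(C)(C)C)COCc1ccccc1
F11 | step 5 | open-chain C11–C21 hydroxy ketone | C(OCc1ccccc1)[C@@H](O)C[C@H](C)CC(=O)C[C@@H](C)C[C@H](O[Si](C)(C)C(C)(C)C)COCc1ccccc1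
F12 | step 24 | allylic C8–O11 ester | COC(=O)/C(C)=C/C[C@@H](OC(=O)CC)[C@H](C)[C@H](O[Si](CC)(CC)CC)C(=O)O[C@@H](C(C)=C)[C@@H]1C[C@H](C)C[C@]2(C[C@@H](C)C[C@@H]([C@@H](O[Si](C)(C)C(C)(C)C)C(C)=C(C)C)O2)O1
F13 | step 24 | tethered C9 B-alkyl-9-BBN | COC(=O)/C(C)=C/C[C@@H](OC(=O)CC)[C@H](C)[C@H](O[Si](CC)(CC)CC)C(=O)O[C@@H]([C@@H](C)CB3C4CCCC3CCC4)[C@@H]1C[C@H](C)C[C@]2(C[C@@H](C)C[C@@H]([C@@H](O[Si](C)(C)C(C)(C)C)C(C)=C(C)C)O2)O1
F14 | step 24 | tethered C9 primary alcohol | COC(=O)/C(C)=C/C[C@@H](OC(=O)CC)[C@H](C)[C@H](O[Si](CC)(CC)CC)C(=O)O[C@@H]([C@@H](C)CO)[C@@H]1C[C@H](C)C[C@]2(C[C@@H](C)C[C@@H]([C@@H](O[Si](C)(C)C(C)(C)C)C(C)=C(C)C)O2)O1
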